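The γ-butyrolactone is disconnected at its C3–C4 bond (lignan C8–C8'). In the key step a dirhodium carbene generated from an open-chain diazoacetate inserts into the methylene C–H that becomes C4, so that the O1–C2–C3–C4–C5 ring closes by 1,5-insertion and the C4 stereocentre is set under catalyst control next to the carbinol centre, which a catalytic asymmetric Mukaiyama aldol has already fixed. The feature exploited is the 1,5-relationship between the α-carbon C3 and the C4–H across the ester oxygen. The precursor is a 3-aryl-3-silyloxypropyl diazoacetate; the guaiacylmethyl group at C3 is added afterwards by trans-selective enolate alkylation, and one fluoride step unmasks the target.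

Key step: step 5

Assumption: the facial sense of the two chiral catalysts (steps 2 and 5) is assigned by analogy with simpler substrates; should a first run show the opposite sense, the antipodal catalyst is used and nothing else changes.

Abbreviations: TIPS = triisopropylsilyl; TBS = tert-butyldimethylsilyl; Rh2(4R-MPPIM)4 = dirhodium tetrakis[methyl (4R)-2-oxo-1-(3-phenylpropanoyl)imidazolidine-4-carboxylate].

Step 1
Reactants: 1 vanillin
Product: 2 3-methoxy-4-(triisopropylsilyloxy)benzaldehyde
Conditions: TIPSCl, imidazole, DMF, rt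
Reagents that add atoms: chlorotriisopropylsilane, CC(C)[Si](Cl)(C(C)C)C(C)C
Why: Imidazole-promoted silylation of the phenol gives an aryl TIPS ether that should survive the hydride, amine-base, carbene and enolate steps and fall to fluoride at the end.

Step 2
Reactants: 2 3-methoxy-4-(triisopropylsilyloxy)benzaldehyde
Product: 3 methyl (3R)-3-(tert-butyldimethylsilyloxy)-3-[3-methoxy-4-(triisopropylsilyloxy)phenyl]propanoate
Conditions: 1-(tert-butyldimethylsilyloxy)-1-methoxyethene, chiral 3,3'-bis[3,5-bis(trifluoromethyl)phenyl]-1,1'-binaphthyl-2,2'-disulfonimide (5 mol %, antipode for Re-face attack), Et2O, −78 °C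
Reagents that add atoms: 1-(tert-butyldimethylsilyloxy)-1-methoxyethene, C=C(OC)O[Si](C)(C)C(C)(C)C
Why: Catalytic asymmetric Mukaiyama aldol addition in which the N-silylated disulfonimide acts as a chiral silylium-type Lewis acid; Re-face attack on the aldehyde sets the (R)-carbinol centre, and silyl transfer from the ketene acetal delivers it directly as its TBS ether.

Step 3
Reactants: 3 methyl (3R)-3-(tert-butyldimethylsilyloxy)-3-[3-methoxy-4-(triisopropylsilyloxy)phenyl]propanoate
Product: 4 (3R)-3-(tert-butyldimethylsilyloxy)-3-[3-methoxy-4-(triisopropylsilyloxy)phenyl]propan-1-ol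
Conditions: i-Bu2AlH (2.5 equiv), CH2Cl2, −78 to 0 °C; aq. potassium sodium tartrate work-up
Reagents that add atoms: none
Why: Ester-to-alcohol reduction with i-Bu2AlH should leave both silyl ethers and the stereocentre untouched.

Step 4
Reactants: 4 (3R)-3-(tert-butyldimethylsilyloxy)-3-[3-methoxy-4-(triisopropylsilyloxy)phenyl]propan-1-ol
Product: 6 (3R)-3-(tert-butyldimethylsilyloxy)-3-[3-methoxy-4-(triisopropylsilyloxy)phenyl]propyl diazoacetate, via tosylhydrazone ester 5 (not isolated)
Conditions: glyoxylic acid chloride p-toluenesulfonylhydrazone, PhNMe2, CH2Cl2, 0 °C; then Et3N, 0 °C to rt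
Reagents that add atoms: 2-[(4-methylphenyl)sulfonylhydrazono]acetyl chloride, Cc1ccc(cc1)S(=O)(=O)N/N=C/C(Cl)=O
Why: O-Acylation by the acid chloride followed by triethylamine-induced loss of p-toluenesulfinate from the tosylhydrazone (Bamford–Stevens-type fragmentation) gives the diazoacetate in one flask without strong base, so the silyl ethers and the stereocentre are unaffected.

Step 5
Reactants: 6 (3R)-3-(tert-butyldimethylsilyloxy)-3-[3-methoxy-4-(triisopropylsilyloxy)phenyl]propyl diazoacetate
Product: 7 (4R)-4-{(R)-(tert-butyldimethylsilyloxy)[3-methoxy-4-(triisopropylsilyloxy)phenyl]methyl}oxolan-2-one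
Conditions: Rh2(4R-MPPIM)4 (2 mol %), CH2Cl2, reflux, slow addition of 6 over 12 h
Reagents that add atoms: none
Why: Loss of N2 from 6 at the dirhodium core gives an electrophilic rhodium carbene that inserts, through a concerted asynchronous three-centre transition state and with retention, into the pro-R C–H bond of the chain methylene two carbons from the ester oxygen, so the C3–C4 bond and the lactone ring are made in one event. The closest known reaction type is the enantioselective intramolecular C–H insertion of 3-substituted propyl diazoacetates to β-substituted γ-butyrolactones under chiral dirhodium carboxamidate catalysis. The oxolan-2-one ring closes in the 1,5-insertion mode (carbene carbon to the fifth chain atom, five-membered ring). The new stereocentre C4 (R) is set under catalyst control by the 4R-carboxamidate ligand sphere, which distinguishes the two diastereotopic hydrogens; the neighbouring (R)-silyloxy centre only has to not override it, and material from the minor enantiomer of 6 should emerge as a separable diastereomer, which raises the optical purity of 7. The step needs site selectivity for this methylene over the activated benzylic methine (1,6) and the O–CH2 group (1,4) and chemoselectivity over carbene dimerisation; the strong five-membered-ring preference of carboxamidate carbenes, steric shielding of the methine by the TBS and aryl groups, and slow addition at high dilution should secure them.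

Step 6
Reactants: 2 3-methoxy-4-(triisopropylsilyloxy)benzaldehyde
Product: 8 [3-methoxy-4-(triisopropylsilyloxy)phenyl]methanol
Conditions: NaBH4, MeOH, 0 °C
Reagents that add atoms: none
Why: Borohydride reduction of the aldehyde; the aryl silyl ether should survive brief exposure at 0 °C.

Step 7
Reactants: 8 [3-methoxy-4-(triisopropylsilyloxy)phenyl]methanol
Product: 9 [4-(bromomethyl)-2-methoxyphenoxy]triisopropylsilane
Conditions: CBr4, PPh3, CH2Cl2, 0 °C
Reagents that add atoms: tetrabromomethane, BrC(Br)(Br)Br
Why: The Appel reaction converts the benzylic alcohol into the bromide under neutral conditions; the electron-rich bromide is used directly.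

Step 8
Reactants: 7 (4R)-4-{(R)-(tert-butyldimethylsilyloxy)[3-methoxy-4-(triisopropylsilyloxy)phenyl]methyl}oxolan-2-one, 9 [4-(bromomethyl)-2-methoxyphenoxy]triisopropylsilane
Product: 11 (3R,4R)-4-{(R)-(tert-butyldimethylsilyloxy)[3-methoxy-4-(triisopropylsilyloxy)phenyl]methyl}-3-[3-methoxy-4-(triisopropylsilyloxy)benzyl]oxolan-2-one, via lithium enolate 10 (not isolated)
Conditions: LiN(i-Pr)2 (1.1 equiv), THF, −78 °C; then 9, DMPU, −78 to −40 °C
Reagents that add atoms: none
Why: Kinetic lithium enolate alkylation of a β-substituted γ-butyrolactone should occur on the ring face opposite the bulky C4 substituent (substrate control), which sets C3 as R, trans to C4.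

Step 9
Reactants: 11 (3R,4R)-4-{(R)-(tert-butyldimethylsilyloxy)[3-methoxy-4-(triisopropylsilyloxy)phenyl]methyl}-3-[3-methoxy-4-(triisopropylsilyloxy)benzyl]oxolan-2-one
Product: 12 (3R,4R)-3-(4-hydroxy-3-methoxybenzyl)-4-[(R)-hydroxy(4-hydroxy-3-methoxyphenyl)methyl]oxolan-2-one (allo-hydroxymatairesinol)
Conditions: Bu4NF (4 equiv), AcOH (4 equiv), THF, 0 °C to rt
Reagents that add atoms: none
Why: Fluoride cleaves the two aryl TIPS ethers and the secondary TBS ether, while the acetic acid buffer keeps phenoxide and alkoxide concentrations low so that neither quinone methide formation (loss of the carbinol configuration) nor translactonisation should intervene.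

Compound list
1 | vanillin | COc1cc(C=O)ccc1O | starting material
2 | 3-methoxy-4-(triisopropylsilyloxy)benzaldehyde | COc1cc(C=O)ccc1O[Si](C(C)C)(C(C)C)C(C)C | intermediate
3 | methyl (3R)-3-(tert-butyldimethylsilyloxy)-3-[3-methoxy-4-(triisopropylsilyloxy)phenyl]propanoate | COC(=O)C[C@@H](O[Si](C)(C)C(C)(C)C)c1ccc(O[Si](C(C)C)(C(C)C)C(C)C)c(OC)c1 | intermediate
4 | (3R)-3-(tert-butyldimethylsilyloxy)-3-[3-methoxy-4-(triisopropylsilyloxy)phenyl]propan-1-ol | OCC[C@@H](O[Si](C)(C)C(C)(C)C)c1ccc(O[Si](C(C)C)(C(C)C)C(C)C)c(OC)c1 | intermediate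
5 | (3R)-3-(tert-butyldimethylsilyloxy)-3-[3-methoxy-4-(triisopropylsilyloxy)phenyl]propyl (E)-2-(tosylhydrazono)acetate (formed in the flask) | Cc1ccc(cc1)S(=O)(=O)N/N=C/C(=O)OCC[C@@H](O[Si](C)(C)C(C)(C)C)c1ccc(O[Si](C(C)C)(C(C)C)C(C)C)c(OC)c1 | intermediate
6 | (3R)-3-(tert-butyldimethylsilyloxy)-3-[3-methoxy-4-(triisopropylsilyloxy)phenyl]propyl diazoacetate | [N-]=[N+]=CC(=O)OCC[C@@H](O[Si](C)(C)C(C)(C)C)c1ccc(O[Si](C(C)C)(C(C)C)C(C)C)c(OC)c1 | intermediate
7 | (4R)-4-{(R)-(tert-butyldimethylsilyloxy)[3-methoxy-4-(triisopropylsilyloxy)phenyl]methyl}oxolan-2-one | C1C(=O)OC[C@@H]1[C@@H](O[Si](C)(C)C(C)(C)C)c1ccc(O[Si](C(C)C)(C(C)C)C(C)C)c(OC)c1 | intermediate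
8 | [3-methoxy-4-(triisopropylsilyloxy)phenyl]methanol | COc1cc(CO)ccc1O[Si](C(C)C)(C(C)C)C(C)C | intermediate
9 | [4-(bromomethyl)-2-methoxyphenoxy]triisopropylsilane | COc1cc(CBr)ccc1O[Si](C(C)C)(C(C)C)C(C)C | intermediate
10 | lithium enolate of 7, lithium (4R)-4-{(R)-(tert-butyldimethylsilyloxy)[3-methoxy-4-(triisopropylsilyloxy)phenyl]methyl}-4,5-dihydrofuran-2-olate (formed in the flask) | C1=C([O-])OC[C@@H]1[C@@H](O[Si](C)(C)C(C)(C)C)c1ccc(O[Si](C(C)C)(C(C)C)C(C)C)c(OC)c1.[Li+] | intermediate
11 | (3R,4R)-4-{(R)-(tert-butyldimethylsilyloxy)[3-methoxy-4-(triisopropylsilyloxy)phenyl]methyl}-3-[3-methoxy-4-(triisopropylsilyloxy)benzyl]oxolan-2-one | COc1cc(C[C@H]2C(=O)OC[C@@H]2[C@@H](O[Si](C)(C)C(C)(C)C)c2ccc(O[Si](C(C)C)(C(C)C)C(C)C)c(OC)c2)ccc1O[Si](C(C)C)(C(C)C)C(C)C | intermediate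
12 | (3R,4R)-3-(4-hydroxy-3-methoxybenzyl)-4-[(R)-hydroxy(4-hydroxy-3-methoxyphenyl)methyl]oxolan-2-one (allo-hydroxymatairesinol) | COc1cc(C[C@H]2C(=O)OC[C@@H]2[C@@H](O)c2ccc(O)c(OC)c2)ccc1O | target

Total step count: 9. Longest linear sequence: 7 steps (1, 2, 3, 4, 5, 8, 9); steps 6 and 7 form the short branch to bromide 9.

Steps most likely to fail

Step 5. The carbene may insert into the activated benzylic methine (six-membered lactone) or the O–CH2 group (β-lactone). The target methylene is inductively deactivated by two β-oxygens, so the carbene may dimerise instead. Facial discrimination may also be eroded by the neighbouring stereocentre. The fallback replaces the C–H insertion by an alkene cyclopropanation that forms the same C3–C4 bond, followed by opening of the temporary three-membered ring. It sets out from aldehyde 2. Wittig olefination with Ph3P=CHCO2Et (toluene, 80 °C) should give ethyl (E)-3-[3-methoxy-4-(triisopropylsilyloxy)phenyl]prop-2-enoate F1. Reduction with i-Bu2AlH gives (E)-3-[3-methoxy-4-(triisopropylsilyloxy)phenyl]prop-2-en-1-ol F2. The acylation and fragmentation conditions of step 4 give, through the allylic tosylhydrazone ester F3, the allylic diazoacetate F4. Rh2(4R-MPPIM)4 (or its antipode) in refluxing CH2Cl2 should then give (1S,5R,6R)-6-[3-methoxy-4-(triisopropylsilyloxy)phenyl]-3-oxabicyclo[3.1.0]hexan-2-one F5, with the aryl group exo as dictated by the E-alkene; this closes the lactone and fixes both future stereocentres in one catalyst-controlled event. Water, with catalytic Sc(OTf)3 in wet hexafluoropropan-2-ol at 0 °C, should open the donor–acceptor cyclopropane at the benzylic carbon with inversion (SN2-type homoconjugate addition). This gives (4R)-4-{(R)-hydroxy[3-methoxy-4-(triisopropylsilyloxy)phenyl]methyl}oxolan-2-one F6. TBSOTf and 2,6-lutidine return the route to lactone 7.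

Step 2. Addition to the electron-rich aldehyde may be slow, and facial selectivity with the unsubstituted acetate ketene acetal may be insufficient. The fallback sets the carbinol centre by reagent-controlled allylboration. From aldehyde 2, (+)-Ipc2B(allyl) (Et2O, −78 °C; NaBO3·4H2O work-up) should add to the Re face and give (R)-1-[3-methoxy-4-(triisopropylsilyloxy)phenyl]but-3-en-1-ol F7. TBSOTf and 2,6-lutidine give tert-butyl{(R)-1-[3-methoxy-4-(triisopropylsilyloxy)phenyl]but-3-enyloxy}dimethylsilane F8. Ozonolysis (O3, CH2Cl2/MeOH, −78 °C) with NaBH4 reduction in the same flask gives alcohol 4, where the route is rejoined.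

Step 9. Once the phenol para to the carbinol is free under basic fluoride, quinone methide formation can epimerise the carbinol carbon and the carbinol alkoxide can translactonise. The hindered secondary TBS ether may also need forcing conditions that degrade the product. The fallback is a staged unmasking from 11. HF·pyridine buffered with pyridine (THF, 0 °C to rt) should remove only the alkyl TBS ether while both phenols stay capped, so no quinone methide can form. This gives (3R,4R)-4-{(R)-hydroxy[3-methoxy-4-(triisopropylsilyloxy)phenyl]methyl}-3-[3-methoxy-4-(triisopropylsilyloxy)benzyl]oxolan-2-one F9. The two aryl silyl ethers are then cleaved quickly with Bu4NF/AcOH (1:1) in THF at −20 °C to give 12.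

Further compounds
F1 | step 5 | ethyl (E)-3-[3-methoxy-4-(triisopropylsilyloxy)phenyl]prop-2-enoate | CCOC(=O)/C=C/c1ccc(O[Si](C(C)C)(C(C)C)C(C)C)c(OC)c1
F2 | step 5 | (E)-3-[3-methoxy-4-(triisopropylsilyloxy)phenyl]prop-2-en-1-ol | OC/C=C/c1ccc(O[Si](C(C)C)(C(C)C)C(C)C)c(OC)c1
F3 | step 5 | (E)-3-[3-methoxy-4-(triisopropylsilyloxy)phenyl]prop-2-enyl (E)-2-(tosylhydrazono)acetate | Cc1ccc(cc1)S(=O)(=O)N/N=C/C(=O)OC/C=C/c1ccc(O[Si](C(C)C)(C(C)C)C(C)C)c(OC)c1
F4 | step 5 | (E)-3-[3-methoxy-4-(triisopropylsilyloxy)phenyl]prop-2-enyl diazoacetate | [N-]=[N+]=CC(=O)OC/C=C/c1ccc(O[Si](C(C)C)(C(C)C)C(C)C)c(OC)c1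
F5 | step 5 | (1S,5R,6R)-6-[3-methoxy-4-(triisopropylsilyloxy)phenyl]-3-oxabicyclo[3.1.0]hexan-2-one | O=C1OC[C@@H]2[C@@H](c3ccc(O[Si](C(C)C)(C(C)C)C(C)C)c(OC)c3)[C@H]12
F6 | step 5 | (4R)-4-{(R)-hydroxy[3-methoxy-4-(triisopropylsilyloxy)phenyl]methyl}oxolan-2-one | C1C(=O)OC[C@@H]1[C@@H](O)c1ccc(O[Si](C(C)C)(C(C)C)C(C)C)c(OC)c1
F7 | step 2 | (R)-1-[3-methoxy-4-(triisopropylsilyloxy)phenyl]but-3-en-1-ol | C=CC[C@@H](O)c1ccc(O[Si](C(C)C)(C(C)C)C(C)C)c(OC)c1
F8 | step 2 | tert-butyl{(R)-1-[3-methoxy-4-(triisopropylsilyloxy)phenyl]but-3-enyloxy}dimethylsilane | C=CC[C@@H](O[Si](C)(C)C(C)(C)C)c1ccc(O[Si](C(C)C)(C(C)C)C(C)C)c(OC)c1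
F9 | step 9 | (3R,4R)-4-{(R)-hydroxy[3-methoxy-4-(triisopropylsilyloxy)phenyl]methyl}-3-[3-methoxy-4-(triisopropylsilyloxy)benzyl]oxolan-2-one | COc1cc(C[C@H]2C(=O)OC[C@@H]2[C@@H](O)c2ccc(O[Si](C(C)C)(C(C)C)C(C)C)c(OC)c2)ccc1O[Si](C(C)C)(C(C)C)C(C)C
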